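**Plan**
Cuts, in retrosynthetic order: the four O-benzyl groups and the C4 oxygen (back to a 2,2-dimethyl-2H-chromene); then the pyran bonds C4–C4a and O1–C2 together; then the C8–CH2 bond of the bridge; last the aryl–acyl bond of ring A.
Enabling feature: in ring B the two pyran bonds start from the adjacent carbons C4a and C8a, and O1 on C8a lies para to the C6 methyl. With the bridge on C8, C4a is the only open carbon ortho to O1. An aryl 1,1-dimethylpropargyl ether on O1 converts this pattern into a chromene on heating.
Forward: ring B comes from 2-methylresorcinol by C–H borylation/oxidation and receives the propargyl ether while it has only one free hydroxyl. Ring A comes from 2,4,6-trihydroxytoluene by acylation, O-methylation and aminomethylation.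
The two benzene rings are joined through an o-quinone methide and all four phenols are benzylated. The pyran ring, the only ring built, then closes thermally; hydration, oxidation and hydrogenolysis finish the target.
Stereochemistry: the single (R) centre is bought with (R)-2-methylbutanoic acid, takes part in no bond formation, and is kept away from strong acid and strong base.

Key step: step 10

Assumption: (R)-2-methylbutanoic acid is taken as a purchasable single enantiomer. The carbinol carbon C4 of 21 forms as both epimers, which does not matter because step 12 makes it planar.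

**Step 1**
Reactants: 1 2-methylresorcinol
Product: 2 2-methyl-1,3-bis(triisopropylsilyloxy)benzene
Conditions: TIPSCl (2.3 equiv), imidazole, DMF, rt to 40 °C
Reagents that add atoms: chlorotriisopropylsilane, CC(C)[Si](Cl)(C(C)C)C(C)C
Why: Routine silyl ether protection of phenols; triisopropylsilyl is chosen because, unlike a benzyl ether, it brings no unhindered aromatic C–H into the borylation of step 2 and it withstands the amine base of step 3.

**Step 2**
Reactants: 2 2-methyl-1,3-bis(triisopropylsilyloxy)benzene
Product: 4 4-methyl-3,5-bis(triisopropylsilyloxy)phenol, via pinacol boronate 3 (not isolated)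
Conditions: [Ir(OMe)(cod)]2 (1.5 mol %), dtbpy (3 mol %), B2pin2 (0.6 equiv), THF, 80 °C; then 30% aq H2O2, 1 M aq NaOH, 0 °C
Reagents that add atoms: bis(pinacolato)diboron, CC1(C)OB(OC1(C)C)B2OC(C)(C)C(C)(C)O2 (its boron is carried only as far as 3); hydrogen peroxide, OO
Why: Sterically controlled iridium-catalysed aromatic C–H borylation followed by boronate oxidation, a known one-pot phenol synthesis; the ring hydrogen para to the methyl group is the only one without an ortho substituent, so the hydroxyl should enter there alone.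

**Step 3**
Reactants: 4 4-methyl-3,5-bis(triisopropylsilyloxy)phenol; 5 3-chloro-3-methylbut-1-yne
Product: 6 2-methyl-5-[(2-methylbut-3-yn-2-yl)oxy]-1,3-bis(triisopropylsilyloxy)benzene
Conditions: CuCl2·2H2O (1 mol %), DBU (1.3 equiv), MeCN, 0 °C
Reagents that add atoms: none
Why: Copper-catalysed O-propargylation of a phenol with a tertiary propargylic chloride; 4 has one free hydroxyl only, so placing the ether now avoids competition from the acidic ring A phenols that would be present after the rings are joined.

**Step 4**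
Reactants: 6 2-methyl-5-[(2-methylbut-3-yn-2-yl)oxy]-1,3-bis(triisopropylsilyloxy)benzene
Product: 7 2-methyl-5-[(2-methylbut-3-yn-2-yl)oxy]benzene-1,3-diol
Conditions: TBAF (2.2 equiv), AcOH (2.2 equiv), THF, 0 °C
Reagents that add atoms: none
Why: Fluoride-mediated silyl ether cleavage, buffered with acetic acid so that the electron-rich resorcinol is not kept as its phenoxide; the tertiary propargyl ether and the terminal alkyne are inert to fluoride.

**Step 5**
Reactants: 8 (R)-2-methylbutanoic acid; 9 2,4,6-trihydroxytoluene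
Product: 11 (2R)-2-methyl-1-(2,4,6-trihydroxy-3-methylphenyl)butan-1-one, via acid chloride 10 (not isolated)
Conditions: (COCl)2, cat. DMF, CH2Cl2, 0 °C to rt; then 9, AlCl3 (3.5 equiv), CH2Cl2/PhNO2, 0 °C to rt; cold 1 M HCl quench
Reagents that add atoms: oxalyl chloride, O=C(Cl)C(=O)Cl (its chlorine is carried only as far as 10)
Why: Acid chloride formation and Friedel–Crafts acylation of an activated phenol; the two open positions of 9 are equivalent, the first acyl group deactivates the ring against a second, and low temperature with short contact time should keep the purchased (R) centre from enolising (to be checked by chiral HPLC on 11).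

**Step 6**
Reactants: 11 (2R)-2-methyl-1-(2,4,6-trihydroxy-3-methylphenyl)butan-1-one
Product: 12 (2R)-1-(2,6-dihydroxy-4-methoxy-3-methylphenyl)-2-methylbutan-1-one
Conditions: Me2SO4 (1.0 equiv), K2CO3 (1.1 equiv), acetone, rt
Reagents that add atoms: dimethyl sulfate, COS(=O)(=O)OC
Why: Williamson-type O-methylation with one equivalent of electrophile; the hydroxyl para to the ketone is the most acidic and the only one that cannot hydrogen-bond to the carbonyl group, which is the known basis of 4-O-selective alkylation of acylphloroglucinols.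

**Step 7**
Reactants: 12 (2R)-1-(2,6-dihydroxy-4-methoxy-3-methylphenyl)-2-methylbutan-1-one
Product: 13 (2R)-1-{3-[(dimethylamino)methyl]-2,6-dihydroxy-4-methoxy-5-methylphenyl}-2-methylbutan-1-one
Conditions: 37% aq CH2O, 40% aq Me2NH (excess), EtOH, 0 °C to rt
Reagents that add atoms: formaldehyde, C=O; dimethylamine, CNC
Why: Mannich aminomethylation at the single unsubstituted carbon of the acylphloroglucinol ring, run near room temperature with excess amine so that the product does not go on to a methylene-bridged dimer.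

**Step 8**
Reactants: 13 (2R)-1-{3-[(dimethylamino)methyl]-2,6-dihydroxy-4-methoxy-5-methylphenyl}-2-methylbutan-1-one; 7 2-methyl-5-[(2-methylbut-3-yn-2-yl)oxy]benzene-1,3-diol
Product: 15 (2R)-1-[3-({2,4-dihydroxy-3-methyl-6-[(2-methylbut-3-yn-2-yl)oxy]phenyl}methyl)-2,6-dihydroxy-4-methoxy-5-methylphenyl]-2-methylbutan-1-one, via o-quinone methide 14 (not isolated)
Conditions: 7 (1.5 equiv), 1,4-dioxane, 60 °C, N2 sweep
Reagents that add atoms: none
Why: Retro-Mannich loss of dimethylamine from the zwitterionic Mannich base gives the acyl-stabilised o-quinone methide 14, which the resorcinol carbon of 7 captures by conjugate addition, the classical entry to unsymmetrical methylene-bridged phloroglucinols; the two nucleophilic carbons of 7 are equivalent, the excess of 7 holds back double alkylation, and 60 °C lies well below the onset of the propargyl ether rearrangement.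

**Step 9**
Reactants: 15 (2R)-1-[3-({2,4-dihydroxy-3-methyl-6-[(2-methylbut-3-yn-2-yl)oxy]phenyl}methyl)-2,6-dihydroxy-4-methoxy-5-methylphenyl]-2-methylbutan-1-one
Product: 16 (2R)-1-[2,6-bis(benzyloxy)-3-({2,4-bis(benzyloxy)-3-methyl-6-[(2-methylbut-3-yn-2-yl)oxy]phenyl}methyl)-4-methoxy-5-methylphenyl]-2-methylbutan-1-one
Conditions: BnBr (5 equiv), K2CO3 (6 equiv), Bu4NI (cat.), DMF, rt to 50 °C
Reagents that add atoms: benzyl bromide, BrCc1ccccc1
Why: Exhaustive Williamson benzylation in a dipolar aprotic solvent, which favours O- over C-alkylation; the benzyl group on the future C5 oxygen leaves O1 as the only oxygen able to close the pyran ring, and the ring A ethers shut off thermal fragmentation of the bridge and phenol oxidation in steps 11 and 12.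

**Step 10**
Reactants: 16 (2R)-1-[2,6-bis(benzyloxy)-3-({2,4-bis(benzyloxy)-3-methyl-6-[(2-methylbut-3-yn-2-yl)oxy]phenyl}methyl)-4-methoxy-5-methylphenyl]-2-methylbutan-1-one
Product: 20 (2R)-1-[2,6-bis(benzyloxy)-3-{[5,7-bis(benzyloxy)-2,2,6-trimethyl-2H-chromen-8-yl]methyl}-4-methoxy-5-methylphenyl]-2-methylbutan-1-one, via allenyl dienone 17 (not isolated), via o-allenylphenol 18 (not isolated), via vinyl o-quinone methide 19 (not isolated)
Conditions: degassed o-xylene, 140 °C, Ar
Reagents that add atoms: none
Why: This is the aromatic propargyl Claisen cascade, the known thermal conversion of aryl 1,1-dimethylpropargyl ethers into 2,2-dimethyl-2H-chromenes: a [3,3] shift joins the alkyne terminus to the unsubstituted ortho carbon (C4–C4a) while O–CMe2 breaks, giving dienone 17, which enolises to the o-allenylphenol 18. A 1,5-hydrogen shift from the new O1–H to the central allene carbon then gives the Z-configured o-quinone methide 19, and a thermal disrotatory oxa-6π electrocyclisation forms O1–C2, so the six-membered pyran ring closes pericyclically rather than by polar attack. No stereocentre is created, because C2 carries two methyl groups and the sp3 carbon of 17 is lost on enolisation, and the neutral medium leaves the (R) centre untouched. Two selectivities are needed, the site of the [3,3] shift and the oxygen that closes the ring. The first is secured because the other ortho carbon bears the bridge methylene, so a shift onto it gives a dienone that cannot enolise and can only revert; the second is secured because the neighbouring C5 oxygen is benzylated, so only O1–H can feed the hydrogen shift. The geminal methyl groups lower the rearrangement temperature, and with no free phenol present the diarylmethane cannot fragment through an o-quinone methide at 140 °C.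

**Step 11**
Reactants: 20 (2R)-1-[2,6-bis(benzyloxy)-3-{[5,7-bis(benzyloxy)-2,2,6-trimethyl-2H-chromen-8-yl]methyl}-4-methoxy-5-methylphenyl]-2-methylbutan-1-one
Product: 21 (2R)-1-[2,6-bis(benzyloxy)-3-{[5,7-bis(benzyloxy)-4-hydroxy-2,2,6-trimethyl-3,4-dihydro-2H-chromen-8-yl]methyl}-4-methoxy-5-methylphenyl]-2-methylbutan-1-one (both C4 epimers)
Conditions: Mn(dpm)3 (10 mol %), PhSiH3 (2 equiv), O2 (1 atm), iPrOH/CH2Cl2, 0 °C to rt
Reagents that add atoms: dioxygen, O=O
Why: Mukaiyama hydration (metal-hydride hydrogen atom transfer, capture of the radical by O2, reduction of the peroxide); the hydrogen atom goes to C3 because this gives the benzylic C4 radical, so oxygen ends up at C4, and any ketone 22 formed directly is simply carried into step 12.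

**Step 12**
Reactants: 21 (2R)-1-[2,6-bis(benzyloxy)-3-{[5,7-bis(benzyloxy)-4-hydroxy-2,2,6-trimethyl-3,4-dihydro-2H-chromen-8-yl]methyl}-4-methoxy-5-methylphenyl]-2-methylbutan-1-one (both C4 epimers)
Product: 22 5,7-bis(benzyloxy)-8-({2,4-bis(benzyloxy)-6-methoxy-5-methyl-3-[(2R)-2-methylbutanoyl]phenyl}methyl)-2,2,6-trimethyl-2,3-dihydro-4H-chromen-4-one
Conditions: Dess–Martin periodinane (1.3 equiv), CH2Cl2, 0 °C to rt
Reagents that add atoms: none
Why: Dess–Martin oxidation of a secondary benzylic alcohol under near-neutral conditions; with all phenols capped nothing else in 21 is oxidised by the reagent, and the (R) centre sees no base.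

**Step 13**
Reactants: 22 5,7-bis(benzyloxy)-8-({2,4-bis(benzyloxy)-6-methoxy-5-methyl-3-[(2R)-2-methylbutanoyl]phenyl}methyl)-2,2,6-trimethyl-2,3-dihydro-4H-chromen-4-one
Product: 23 8-({2,4-dihydroxy-6-methoxy-5-methyl-3-[(2R)-2-methylbutanoyl]phenyl}methyl)-5,7-dihydroxy-2,2,6-trimethyl-2,3-dihydro-4H-chromen-4-one (CNP0303209.1)
Conditions: H2 (1 atm), 10% Pd/C, EtOAc/MeOH, rt
Reagents that add atoms: none
Why: Catalytic hydrogenolysis of four aryl benzyl ethers under neutral conditions; the two aryl ketones are vinylogous esters that become hydrogen-bonded as the phenols appear and should resist reduction, and the diarylmethane bonds, the methyl ether and the (R) centre are untouched.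

**Compound list**
1 | 2-methylresorcinol (2-methylbenzene-1,3-diol) | Cc1c(O)cccc1O | starting material
2 | 2-methyl-1,3-bis(triisopropylsilyloxy)benzene | Cc1c(O[Si](C(C)C)(C(C)C)C(C)C)cccc1O[Si](C(C)C)(C(C)C)C(C)C | intermediate
3 | 2-[4-methyl-3,5-bis(triisopropylsilyloxy)phenyl]-4,4,5,5-tetramethyl-1,3,2-dioxaborolane (not isolated) | Cc1c(O[Si](C(C)C)(C(C)C)C(C)C)cc(B2OC(C)(C)C(C)(C)O2)cc1O[Si](C(C)C)(C(C)C)C(C)C | intermediate
4 | 4-methyl-3,5-bis(triisopropylsilyloxy)phenol | Cc1c(O[Si](C(C)C)(C(C)C)C(C)C)cc(O)cc1O[Si](C(C)C)(C(C)C)C(C)C | intermediate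
5 | 3-chloro-3-methylbut-1-yne | CC(C)(Cl)C#C | starting material
6 | 2-methyl-5-[(2-methylbut-3-yn-2-yl)oxy]-1,3-bis(triisopropylsilyloxy)benzene | Cc1c(O[Si](C(C)C)(C(C)C)C(C)C)cc(OC(C)(C)C#C)cc1O[Si](C(C)C)(C(C)C)C(C)C | intermediate
7 | 2-methyl-5-[(2-methylbut-3-yn-2-yl)oxy]benzene-1,3-diol | Cc1c(O)cc(OC(C)(C)C#C)cc1O | intermediate
8 | (R)-2-methylbutanoic acid | CC[C@@H](C)C(=O)O | starting material
9 | 2,4,6-trihydroxytoluene (2-methylbenzene-1,3,5-triol) | Cc1c(O)cc(O)cc1O | starting material
10 | (R)-2-methylbutanoyl chloride (not isolated) | CC[C@@H](C)C(=O)Cl | intermediate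
11 | (2R)-2-methyl-1-(2,4,6-trihydroxy-3-methylphenyl)butan-1-one | CC[C@@H](C)C(=O)c1c(O)cc(O)c(C)c1O | intermediate
12 | (2R)-1-(2,6-dihydroxy-4-methoxy-3-methylphenyl)-2-methylbutan-1-one | CC[C@@H](C)C(=O)c1c(O)cc(OC)c(C)c1O | intermediate
13 | (2R)-1-{3-[(dimethylamino)methyl]-2,6-dihydroxy-4-methoxy-5-methylphenyl}-2-methylbutan-1-one | CC[C@@H](C)C(=O)c1c(O)c(C)c(OC)c(CN(C)C)c1O | intermediate
14 | 3-hydroxy-5-methoxy-4-methyl-2-[(2R)-2-methylbutanoyl]-6-methylidenecyclohexa-2,4-dien-1-one, ring A o-quinone methide (not isolated) | CC[C@@H](C)C(=O)C1=C(O)C(C)=C(OC)C(=C)C1=O | intermediate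
15 | (2R)-1-[3-({2,4-dihydroxy-3-methyl-6-[(2-methylbut-3-yn-2-yl)oxy]phenyl}methyl)-2,6-dihydroxy-4-methoxy-5-methylphenyl]-2-methylbutan-1-one | CC[C@@H](C)C(=O)c1c(O)c(C)c(OC)c(Cc2c(O)c(C)c(O)cc2OC(C)(C)C#C)c1O | intermediate
16 | (2R)-1-[2,6-bis(benzyloxy)-3-({2,4-bis(benzyloxy)-3-methyl-6-[(2-methylbut-3-yn-2-yl)oxy]phenyl}methyl)-4-methoxy-5-methylphenyl]-2-methylbutan-1-one, key-step precursor | CC[C@@H](C)C(=O)c1c(OCc3ccccc3)c(C)c(OC)c(Cc2c(OCc4ccccc4)c(C)c(OCc5ccccc5)cc2OC(C)(C)C#C)c1OCc6ccccc6 | intermediate
17 | product of the [3,3] shift, ring B as a 6-(3-methylbuta-1,2-dien-1-yl)cyclohexa-2,4-dien-1-one, transient sp3 carbon unassigned (not isolated) | CC[C@@H](C)C(=O)c1c(OCc3ccccc3)c(C)c(OC)c(CC2=C(OCc4ccccc4)C(C)=C(OCc5ccccc5)C(C=C=C(C)C)C2=O)c1OCc6ccccc6 | intermediate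
18 | o-allenylphenol, ring B as a 2-(3-methylbuta-1,2-dien-1-yl)phenol (not isolated) | CC[C@@H](C)C(=O)c1c(OCc3ccccc3)c(C)c(OC)c(Cc2c(OCc4ccccc4)c(C)c(OCc5ccccc5)c(C=C=C(C)C)c2O)c1OCc6ccccc6 | intermediate
19 | vinyl o-quinone methide, ring B as a (6Z)-6-(3-methylbut-2-en-1-ylidene)cyclohexa-2,4-dien-1-one (not isolated) | CC[C@@H](C)C(=O)c1c(OCc3ccccc3)c(C)c(OC)c(CC2=C(OCc4ccccc4)C(C)=C(OCc5ccccc5)/C(=C/C=C(C)C)C2=O)c1OCc6ccccc6 | intermediate
20 | (2R)-1-[2,6-bis(benzyloxy)-3-{[5,7-bis(benzyloxy)-2,2,6-trimethyl-2H-chromen-8-yl]methyl}-4-methoxy-5-methylphenyl]-2-methylbutan-1-one, key-step product | CC[C@@H](C)C(=O)c1c(OCc3ccccc3)c(C)c(OC)c(Cc2c(OCc4ccccc4)c(C)c(OCc5ccccc5)c7C=CC(C)(C)Oc27)c1OCc6ccccc6 | intermediate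
21 | (2R)-1-[2,6-bis(benzyloxy)-3-{[5,7-bis(benzyloxy)-4-hydroxy-2,2,6-trimethyl-3,4-dihydro-2H-chromen-8-yl]methyl}-4-methoxy-5-methylphenyl]-2-methylbutan-1-one, both C4 epimers | CC[C@@H](C)C(=O)c1c(OCc3ccccc3)c(C)c(OC)c(Cc2c(OCc4ccccc4)c(C)c(OCc5ccccc5)c7C(O)CC(C)(C)Oc27)c1OCc6ccccc6 | intermediate
22 | 5,7-bis(benzyloxy)-8-({2,4-bis(benzyloxy)-6-methoxy-5-methyl-3-[(2R)-2-methylbutanoyl]phenyl}methyl)-2,2,6-trimethyl-2,3-dihydro-4H-chromen-4-one | CC[C@@H](C)C(=O)c1c(OCc3ccccc3)c(C)c(OC)c(Cc2c(OCc4ccccc4)c(C)c(OCc5ccccc5)c7C(=O)CC(C)(C)Oc27)c1OCc6ccccc6 | intermediate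
23 | 8-({2,4-dihydroxy-6-methoxy-5-methyl-3-[(2R)-2-methylbutanoyl]phenyl}methyl)-5,7-dihydroxy-2,2,6-trimethyl-2,3-dihydro-4H-chromen-4-one (CNP0303209.1) | CC[C@@H](C)C(=O)c1c(O)c(C)c(OC)c(Cc2c(O)c(C)c(O)c3c2OC(C)(C)CC3=O)c1O | target

**Step count**
Total step count: 13.
Longest linear sequence: 10 steps (steps 1–4, then 8–13, from 2-methylresorcinol). The ring A branch (steps 5–7) joins at step 8.

**Steps most likely to fail**

Step 8 (bridge formation). A second o-quinone methide may add to the remaining free carbon of ring B. The Mannich base may condense with itself by ipso substitution. Amine loss may also be too slow at a temperature the propargyl ether tolerates. The fallback reverses the roles of the two rings. Setting out from 7, aminomethylation with one equivalent each of CH2O and Me2NH in EtOH should give 4-[(dimethylamino)methyl]-2-methyl-5-[(2-methylbut-3-yn-2-yl)oxy]benzene-1,3-diol F1. F1 is then warmed in dioxane with ketone 12, which is acidic enough to protonate the amine. This should release 3-hydroxy-2-methyl-6-methylidene-5-[(2-methylbut-3-yn-2-yl)oxy]cyclohexa-2,4-dien-1-one F2. The only free ring carbon of 12 adds to F2, so the nucleophile cannot be alkylated twice, and the sequence returns to the route at 15.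

Step 9 (fourfold benzylation). The ring B phenoxide may be benzylated at its free carbon. Ring A may be C-benzylated with loss of aromaticity. The hindered, hydrogen-bonded hydroxyls may also react incompletely. The fallback never exposes a ring B phenoxide to benzyl bromide. Setting out from 15, a Mitsunobu etherification (BnOH, PPh3, DIAD, THF) acts on the neutral phenols. It should cap the two non-chelated ring B hydroxyls first, giving (2R)-1-[3-({2,4-bis(benzyloxy)-3-methyl-6-[(2-methylbut-3-yn-2-yl)oxy]phenyl}methyl)-2,6-dihydroxy-4-methoxy-5-methylphenyl]-2-methylbutan-1-one F3. Any ring A ether formed at this stage is harmless. The two remaining ring A hydroxyls, whose anions are acyl-stabilised, are then benzylated with BnBr and K2CO3 in DMF, which returns to the route at 16.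

Step 11 (hydration of the chromene). Hydrogen atom transfer to the hindered 1,2-disubstituted alkene may be slow. The benzylic radical may be reduced to the chroman instead of being trapped by O2. Peroxyl radicals may also attack the doubly benzylic bridge. The fallback replaces radical control by polar control of the regiochemistry. Setting out from 20, NBS in wet DMSO should form a bromonium ion that water opens at the benzylic carbon. This gives the trans bromohydrin (2R)-1-[2,6-bis(benzyloxy)-3-{[5,7-bis(benzyloxy)-3-bromo-4-hydroxy-2,2,6-trimethyl-3,4-dihydro-2H-chromen-8-yl]methyl}-4-methoxy-5-methylphenyl]-2-methylbutan-1-one F4. Both aromatic rings are fully substituted and offer no site for ring bromination. Radical debromination (Bu3SnH, AIBN, toluene, 80 °C) then returns to the route at 21.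

**Further compounds**
F1 | step 8 | 4-[(dimethylamino)methyl]-2-methyl-5-[(2-methylbut-3-yn-2-yl)oxy]benzene-1,3-diol | Cc1c(O)cc(OC(C)(C)C#C)c(CN(C)C)c1O
F2 | step 8 | 3-hydroxy-2-methyl-6-methylidene-5-[(2-methylbut-3-yn-2-yl)oxy]cyclohexa-2,4-dien-1-one (transient) | C=C1C(OC(C)(C)C#C)=CC(O)=C(C)C1=O
F3 | step 9 | (2R)-1-[3-({2,4-bis(benzyloxy)-3-methyl-6-[(2-methylbut-3-yn-2-yl)oxy]phenyl}methyl)-2,6-dihydroxy-4-methoxy-5-methylphenyl]-2-methylbutan-1-one | CC[C@@H](C)C(=O)c1c(O)c(C)c(OC)c(Cc2c(OCc3ccccc3)c(C)c(OCc3ccccc3)cc2OC(C)(C)C#C)c1O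
F4 | step 11 | trans-3-bromo-4-hydroxychroman derived from 20, formed as the two trans diastereomers, the (3R,4S) isomer drawn | CC[C@@H](C)C(=O)c1c(OCc3ccccc3)c(C)c(OC)c(Cc2c(OCc4ccccc4)c(C)c(OCc5ccccc5)c7[C@H](O)[C@@H](Br)C(C)(C)Oc27)c1OCc6ccccc6
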